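**Assumption:** the target has no stereocentre and no stereogenic double bond, so it is one achiral compound and no asymmetric step is needed.

## Retrosynthetic overview

1. Target 15 is cut at the ring A C6–CH2 bond: aryl chloride 6 plus the acyloxymethyl trifluoroborate 13, an α-oxygenated carbanion (hydroxymethyl-anion) equivalent that already carries the whole haematommate unit.
2. 13 comes from haematommic acid 10 by carboxylate O-alkylation with bromomethyl boronate 11; 10 comes from methyl orsellinate 7 by C3 formylation and ester hydrolysis.
3. 6 comes from 1-chloro-3,5-dimethoxybenzene 1 by two directed ortho-lithiations (MeI, then ClCO2Me) and O-demethylation.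
4. No ring is formed: both benzene rings are bought. Ring A is finished in steps 1–3, ring B in steps 4–6, and the two are joined in step 7 without protecting groups.

## Route

**Step 1**
Reactants: 1 1-chloro-3,5-dimethoxybenzene
Product: 3 5-chloro-1,3-dimethoxy-2-methylbenzene, via (4-chloro-2,6-dimethoxyphenyl)lithium 2 (not isolated)
Conditions: n-BuLi (1.1 equiv), TMEDA (1.1 equiv), THF, −78 to 0 °C, 1 h; MeI (1.5 equiv), −78 °C to rt
Reagents that add atoms: iodomethane, CI
Why: directed ortho-metalation at the position flanked by both methoxy groups (doubly coordinated, most acidic, and para to Cl so no aryne can form), then SN2 methylation of the aryllithium.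

**Step 2**
Reactants: 3 5-chloro-1,3-dimethoxy-2-methylbenzene
Product: 5 methyl 6-chloro-2,4-dimethoxy-3-methylbenzoate, via (6-chloro-2,4-dimethoxy-3-methylphenyl)lithium 4 (not isolated)
Conditions: s-BuLi (1.15 equiv), TMEDA, THF, −78 °C, 1 h; cannulate into ClCO2Me (3 equiv), THF, −78 °C to rt
Reagents that add atoms: methyl chloroformate, COC(Cl)=O
Why: second directed ortho-metalation at the only ring C–H type left, between OMe and Cl (cooperative acidification), held at −78 °C so the ortho-chloroaryllithium does not lose LiCl, then acylation with excess chloroformate by inverse addition to avoid ketone formation.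

**Step 3**
Reactants: 5 methyl 6-chloro-2,4-dimethoxy-3-methylbenzoate
Product: 6 methyl 6-chloro-2,4-dihydroxy-3-methylbenzoate
Conditions: BBr3 (3 equiv), CH2Cl2, −78 to 0 °C (rt if needed); ice/H2O
Reagents that add atoms: none
Why: Lewis-acid aryl methyl ether cleavage (bromide SN2 on the O-methyl of the boron-complexed ether), which is faster than cleavage of the hindered methyl ester flanked by Cl and O, and is followed to stop before the ester is touched.

**Step 4**
Reactants: 7 methyl orsellinate (methyl 2,4-dihydroxy-6-methylbenzoate)
Product: 9 methyl haematommate (methyl 3-formyl-2,4-dihydroxy-6-methylbenzoate), via methyl 3-[chloro(methoxy)methyl]-2,4-dihydroxy-6-methylbenzoate 8 (not isolated)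
Conditions: TiCl4 (3 equiv), Cl2CHOMe (1.3 equiv), CH2Cl2, −10 to 0 °C, 2 h; 1 M HCl/ice; chromatography or crystallisation
Reagents that add atoms: dichloromethyl methyl ether, COC(Cl)Cl; water, O
Why: Rieche formylation, in which the titanium phenoxides deliver the electrophile to C3, the position ortho to both oxygens and less hindered than C5; the racemic α-chloro ether 8 is hydrolysed on work-up and any minor 5-formyl isomer is separated.

**Step 5**
Reactants: 9 methyl haematommate
Product: 10 haematommic acid (3-formyl-2,4-dihydroxy-6-methylbenzoic acid)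
Conditions: conc. H2SO4, 0 °C to rt, 2 h; pour onto ice, filter
Reagents that add atoms: water, O
Why: AAC1 ester hydrolysis through the acylium ion, which is favoured for a di-ortho-substituted benzoate with ortho/para hydroxyl donors (mesitoate-type), and avoids hot alkali that a hindered ester next to an aldehyde would not tolerate.

**Step 6**
Reactants: 10 haematommic acid; 11 2-(bromomethyl)-4,4,5,5-tetramethyl-1,3,2-dioxaborolane
Product: 13 potassium trifluoro{[(3-formyl-2,4-dihydroxy-6-methylbenzoyl)oxy]methyl}borate, via pinacol boronate ester 12 (not isolated)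
Conditions: KHCO3 (1.05 equiv), DMF, rt, 30 min; 11 (1.1 equiv), rt to 40 °C; then aq KHF2 (3.5 equiv), MeOH, 0 °C to rt; hot acetone extraction, Et2O precipitation
Reagents that add atoms: potassium hydrogen difluoride, [K+].F[H-]F
Why: hydrogencarbonate deprotonates only the carboxylic acid (both phenols are chelated and far less acidic), the carboxylate displaces bromide from the α-bromo boronate (Matteson-type substitution through the boron ate complex), and fluoride exchange gives the bench-stable trifluoroborate.

**Step 7**
Reactants: 6 methyl 6-chloro-2,4-dihydroxy-3-methylbenzoate; 13 potassium trifluoro{[(3-formyl-2,4-dihydroxy-6-methylbenzoyl)oxy]methyl}borate (1.3 equiv)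
Product: 15 methyl 6-{[(3-formyl-2,4-dihydroxy-6-methylbenzoyl)oxy]methyl}-2,4-dihydroxy-3-methylbenzoate, via boronic acid 14 (not isolated)
Conditions: Pd(OAc)2 (5 mol %), RuPhos (2-dicyclohexylphosphino-2′,6′-diisopropoxybiphenyl, 10 mol %), K2CO3 (6 equiv), degassed 1,4-dioxane/H2O 10:1, 90 °C; 1 M HCl to pH 3
Reagents that add atoms: none
Why: Proposed new method: a Suzuki–Miyaura sp2–sp3 coupling in which the oxygen-bearing CH2, normally an electrophilic carbon, is delivered as a carbanion equivalent to the equally electrophilic C–Cl carbon ortho to the ester; RuPhos-ligated zerovalent palladium inserts into the 2-chlorobenzoate C–Cl bond, base and water slowly unmask 13 to boronic acid 14, transmetalation is helped by the neighbouring acyloxy oxygen and the CH2 group has no β-hydrogen; the closest known reaction type is the palladium-catalysed coupling of potassium acetoxymethyl- and alkoxymethyltrifluoroborates with aryl chlorides, where an unhindered acetate is cleaved by the aqueous base, whereas this 2,6-disubstituted, phenoxide-deactivated aroyl ester should survive, the benzylic carbon is meta to both phenoxides so no quinone methide can form, and no stereocentre is created.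

## Compound list

1 | 1-chloro-3,5-dimethoxybenzene | COc1cc(Cl)cc(OC)c1 | starting material
2 | (4-chloro-2,6-dimethoxyphenyl)lithium (not isolated) | [Li]c1c(OC)cc(Cl)cc1OC | intermediate
3 | 5-chloro-1,3-dimethoxy-2-methylbenzene | COc1cc(Cl)cc(OC)c1C | intermediate
4 | (6-chloro-2,4-dimethoxy-3-methylphenyl)lithium (not isolated) | [Li]c1c(Cl)cc(OC)c(C)c1OC | intermediate
5 | methyl 6-chloro-2,4-dimethoxy-3-methylbenzoate | COC(=O)c1c(Cl)cc(OC)c(C)c1OC | intermediate
6 | methyl 6-chloro-2,4-dihydroxy-3-methylbenzoate | COC(=O)c1c(Cl)cc(O)c(C)c1O | intermediate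
7 | methyl orsellinate (methyl 2,4-dihydroxy-6-methylbenzoate) | COC(=O)c1c(C)cc(O)cc1O | starting material
8 | methyl 3-[chloro(methoxy)methyl]-2,4-dihydroxy-6-methylbenzoate (racemic, not isolated) | COC(Cl)c1c(O)cc(C)c(C(=O)OC)c1O | intermediate
9 | methyl haematommate (methyl 3-formyl-2,4-dihydroxy-6-methylbenzoate) | COC(=O)c1c(C)cc(O)c(C=O)c1O | intermediate
10 | haematommic acid (3-formyl-2,4-dihydroxy-6-methylbenzoic acid) | OC(=O)c1c(C)cc(O)c(C=O)c1O | intermediate
11 | 2-(bromomethyl)-4,4,5,5-tetramethyl-1,3,2-dioxaborolane | BrCB1OC(C)(C)C(C)(C)O1 | starting material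
12 | (4,4,5,5-tetramethyl-1,3,2-dioxaborolan-2-yl)methyl 3-formyl-2,4-dihydroxy-6-methylbenzoate (not isolated) | CC1(C)OB(COC(=O)c2c(C)cc(O)c(C=O)c2O)OC1(C)C | intermediate
13 | potassium trifluoro{[(3-formyl-2,4-dihydroxy-6-methylbenzoyl)oxy]methyl}borate | [K+].F[B-](F)(F)COC(=O)c1c(C)cc(O)c(C=O)c1O | intermediate
14 | {[(3-formyl-2,4-dihydroxy-6-methylbenzoyl)oxy]methyl}boronic acid (not isolated) | OB(O)COC(=O)c1c(C)cc(O)c(C=O)c1O | intermediate
15 | methyl 6-{[(3-formyl-2,4-dihydroxy-6-methylbenzoyl)oxy]methyl}-2,4-dihydroxy-3-methylbenzoate | COC(=O)c1c(COC(=O)c2c(C)cc(O)c(C=O)c2O)cc(O)c(C)c1O | target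

## Step count

Total: 7 steps. Longest linear sequence: 4 steps (steps 1, 2, 3, 7, or equally steps 4, 5, 6, 7).

## Three steps most likely to fail, with fallbacks

**Step 7 (the fragment-joining coupling).** The likely problems are slow oxidative addition into the phenoxide-rich aryl chloride and base-mediated loss of the ester. The fallback sets out from 6 and comes back at 15. Both phenols of 6 are masked with MOMCl and NaH in DMF at 0 °C to give methyl 6-chloro-2,4-bis(methoxymethoxy)-3-methylbenzoate F1, a neutral, more electron-poor 2-chlorobenzoate. F1 is coupled with 13 using the same Pd(OAc)2/RuPhos system but with only 4 equiv of K2CO3 and a shorter reaction time, giving [2-(methoxycarbonyl)-3,5-bis(methoxymethoxy)-4-methylphenyl]methyl 3-formyl-2,4-dihydroxy-6-methylbenzoate F2. The two acetals are then removed with 2 M HCl in THF at 40 °C, which leaves the hindered benzylic ester, the methyl ester and the aldehyde untouched, to give 15.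

**Step 4 (regiochemistry of formylation, C3 against C5).** The fallback sets out from 7 and comes back at 9, placing the carbon at C3 by a sigmatropic route. Allyl bromide and K2CO3 in refluxing acetone alkylate only the non-chelated 4-hydroxyl to give methyl 4-(allyloxy)-2-hydroxy-6-methylbenzoate F3. Aromatic Claisen rearrangement in N,N-diethylaniline at 190 °C goes to C3, the position between the two oxygens that the chelated salicylate favours and that is not flanked by the methyl group, giving methyl 2,4-dihydroxy-6-methyl-3-(prop-2-en-1-yl)benzoate F4. RuHCl(CO)(PPh3)3 in toluene at 80 °C moves the double bond into conjugation to give methyl 2,4-dihydroxy-6-methyl-3-[(E)-prop-1-en-1-yl]benzoate F5. Ozonolysis (O3, CH2Cl2/MeOH, −78 °C, then Me2S) cuts the alkene to the aldehyde 9.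

**Step 6 (making the boron reagent on a salicylic acid that can chelate boron, O-alkylate at a phenol or decarboxylate).** The fallback sets out from 10 and comes back at 15, replacing boron with tin and passing by 13. The potassium salt of 10 (KHCO3, DMF, rt) is alkylated with tributyl(iodomethyl)stannane, a non-Lewis-acidic electrophile, to give (tributylstannyl)methyl 3-formyl-2,4-dihydroxy-6-methylbenzoate F6. F6 is then joined to 6 in an anhydrous Stille coupling (Pd2(dba)3, P(t-Bu)3, CsF, 1,4-dioxane, 100 °C). The α-oxygenated CH2 group transfers in preference to butyl, and with no water or hydroxide present the ester cannot hydrolyse, so 15 is obtained directly.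

## Further compounds

F1 | step 7 | methyl 6-chloro-2,4-bis(methoxymethoxy)-3-methylbenzoate | COCOc1cc(Cl)c(C(=O)OC)c(OCOC)c1C
F2 | step 7 | [2-(methoxycarbonyl)-3,5-bis(methoxymethoxy)-4-methylphenyl]methyl 3-formyl-2,4-dihydroxy-6-methylbenzoate | COCOc1cc(COC(=O)c2c(C)cc(O)c(C=O)c2O)c(C(=O)OC)c(OCOC)c1C
F3 | step 4 | methyl 4-(allyloxy)-2-hydroxy-6-methylbenzoate | COC(=O)c1c(C)cc(OCC=C)cc1O
F4 | step 4 | methyl 2,4-dihydroxy-6-methyl-3-(prop-2-en-1-yl)benzoate | COC(=O)c1c(C)cc(O)c(CC=C)c1O
F5 | step 4 | methyl 2,4-dihydroxy-6-methyl-3-[(E)-prop-1-en-1-yl]benzoate | COC(=O)c1c(C)cc(O)c(/C=C/C)c1O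
F6 | step 6 | (tributylstannyl)methyl 3-formyl-2,4-dihydroxy-6-methylbenzoate | CCCC[Sn](CCCC)(CCCC)COC(=O)c1c(C)cc(O)c(C=O)c1O
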